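**Retrosynthetic overview**
1. Target 23 ⇐ triol ketone 20 by triple angeloylation with three molecules of angelic acid 21 (last step). Cyclohexanone ring ⇐ 6-endo radical closure (C3–C4) of a cyclobutyl iodide obtained by strain-release hydroiodination of acyl bicyclobutane 17.
2. 17 ⇐ α-diazo enone 16 by Rh2(OAc)4-catalysed intramolecular carbene cyclopropanation of a cycloheptene (C11–C4 and C11–C5 bonds).
3. Cycloheptene ⇐ one-carbon ring expansion (vinyl 1,2-shift, loss of N2) of cyclohexenone 4 with methyl 2-diazopropanoate, inserting quaternary C6. C7/C8 diol by lactone-controlled hydroxylation and reduction.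
4. 4 ⇐ 3-methylcyclohex-2-enone by CBS reduction, Eschenmoser–Claisen rearrangement (quaternary C10) and allylic oxidation.
5. Ring order: six-membered carbocycle (purchased) → expanded to the seven-membered ring → bicyclobutane (cyclobutane core) → cyclohexanone ring.

Assumption: positions in the Why lines use longipinane numbering (C1 ketone, C3 methyl-bearing CH, C4/C5/C10/C11 cyclobutane, C6 quaternary carbon, its oxygenated methyl called C15, C7/C8 secondary oxygenated carbons, C13 methyl on C10).

**Route**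

Step 1
Reactants: 1 3-methylcyclohex-2-en-1-one
Product: 2 (S)-3-methylcyclohex-2-en-1-ol
Conditions: (R)-2-methyl-CBS-oxazaborolidine C18H20BNO (10 mol%), BH3·SMe2, THF, −20 °C; MeOH, aqueous work-up
Reagents that add atoms: none
Why: Corey–Bakshi–Shibata reduction, in which the oxazaborolidine–borane complex delivers hydride to one carbonyl face (alkenyl arm as the large group) to give the S carbinol.

Step 2
Reactants: 2 (S)-3-methylcyclohex-2-en-1-ol
Product: 3 N,N-dimethyl-2-[(1S)-1-methylcyclohex-2-en-1-yl]acetamide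
Conditions: MeC(OMe)2NMe2 (3 equiv), xylenes, 140 °C, MeOH distilled off
Reagents that add atoms: N,N-dimethylacetamide dimethyl acetal, CC(OC)(OC)N(C)C
Why: Eschenmoser–Claisen [3,3] rearrangement, whose suprafacial transfer from the C–O bond to the methyl-bearing alkene carbon creates quaternary C10 with complete chirality transfer.

Step 3
Reactants: 3 N,N-dimethyl-2-[(1S)-1-methylcyclohex-2-en-1-yl]acetamide
Product: 4 N,N-dimethyl-2-[(1S)-1-methyl-4-oxocyclohex-2-en-1-yl]acetamide
Conditions: Rh2(cap)4 (cap = caprolactamate C6H10NO, 1 mol%), t-BuOOH (5 equiv), K2CO3, CH2Cl2, 23 °C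
Reagents that add atoms: tert-butyl hydroperoxide, CC(C)(C)OO
Why: Catalytic allylic C–H oxidation (tert-butylperoxyl radical chain) at the only allylic CH2 gives the 4,4-disubstituted enone without touching the quaternary centre.

Step 4
Reactants: 5 L-alanine methyl ester hydrochloride
Product: 6 methyl 2-diazopropanoate
Conditions: NaNO2, H2O/CH2Cl2, cat. H2SO4, −5 °C
Reagents that add atoms: NaNO2, [Na+].[O-]N=O
Why: Diazotisation of an α-amino ester, where the diazonium ion loses the acidic α-proton to give the stabilised α-diazo ester (the alanine stereocentre is erased).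

Step 5
Reactants: 4 N,N-dimethyl-2-[(1S)-1-methyl-4-oxocyclohex-2-en-1-yl]acetamide; 6 methyl 2-diazopropanoate
Product: 7 methyl (1R,4S)-4-[2-(dimethylamino)-2-oxoethyl]-1,4-dimethyl-7-oxocyclohept-2-ene-1-carboxylate
Conditions: Sc(OTf)3 (10 mol%), chiral pipecolic-acid-derived N,N′-dioxide ligand (12 mol%, enantiomer chosen for 1R), 6 (1.5 equiv), CH2Cl2, −20 °C
Reagents that add atoms: none
Why: Proposed new method: the chiral Sc(OTf)3–N,N′-dioxide Lewis acid binds the enone carbonyl of 4 and directs 1,2-addition of the diazo carbon of 6 to one face; in the diazonium betaine the vinyl carbon, the better migrating group once conjugation is lost, lies anti-periplanar to N2 and undergoes the 1,2-shift with loss of N2, so the seven-membered ring and quaternary C6 (1R) form in one catalyst-controlled Tiffeneau–Demjanov-type homologation; the closest known reactions are chiral-Lewis-acid-catalysed ring expansions of saturated cyclohexanones with α-alkyl-α-diazo esters and racemic BF3-promoted vinyl-migrating expansions of cyclohexenones, the enantioselective enone version being untested.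

Step 6
Reactants: 7 methyl (1R,4S)-4-[2-(dimethylamino)-2-oxoethyl]-1,4-dimethyl-7-oxocyclohept-2-ene-1-carboxylate
Product: 9 bridged keto lactone 2-[(1R,4S,6S)-1,4-dimethyl-8,9-dioxo-7-oxabicyclo[4.2.1]non-2-en-4-yl]-N,N-dimethylacetamide, via hydroxy keto ester 8 (not isolated)
Conditions: KN(SiMe3)2, THF, −78 °C; 2-(phenylsulfonyl)-3-phenyloxaziridine; AcOH; then camphor-10-sulfonic acid (cat.), PhMe, 80 °C
Reagents that add atoms: 2-(phenylsulfonyl)-3-phenyloxaziridine, O=S(=O)(c1ccccc1)N1OC1c1ccccc1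
Why: Davis α-hydroxylation of the only possible ketone enolate (C8) followed by acid-catalysed translactonisation; the oxidant approaches anti to the C6 methyl, and only the C8 epimer with hydroxyl cis to the ester can close the γ-lactone, the other being funnelled through the enol, which fixes C8.

Step 7
Reactants: 9 2-[(1R,4S,6S)-1,4-dimethyl-8,9-dioxo-7-oxabicyclo[4.2.1]non-2-en-4-yl]-N,N-dimethylacetamide
Product: 10 2-[(1S,4S,5S,6S)-5,6-dihydroxy-4-(hydroxymethyl)-1,4-dimethylcyclohept-2-en-1-yl]-N,N-dimethylacetamide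
Conditions: LiBH4 (4 equiv), THF, 0 → 23 °C; cold 1 M HCl work-up
Reagents that add atoms: none
Why: LiBH4 reduction in which hydride reaches the C7 ketone (on the one-atom bridge) from the face of the flat two-atom lactone bridge, anti to the substituted four-carbon bridge, giving C7–OH trans to C8–O and cis to the C6 methyl; excess LiBH4 then opens the lactone to the primary and C8 alcohols while the tertiary amide is inert.

Step 8
Reactants: 10 2-[(1S,4S,5S,6S)-5,6-dihydroxy-4-(hydroxymethyl)-1,4-dimethylcyclohept-2-en-1-yl]-N,N-dimethylacetamide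
Product: 11 2-[(1S,4S,5S,6S)-5,6-bis(tert-butyldimethylsilyloxy)-4-[(tert-butyldimethylsilyloxy)methyl]-1,4-dimethylcyclohept-2-en-1-yl]-N,N-dimethylacetamide
Conditions: TBSOTf (3.6 equiv), 2,6-lutidine, CH2Cl2, 0 → 23 °C
Reagents that add atoms: tert-butyldimethylsilyl triflate, CC(C)(C)[Si](C)(C)OS(=O)(=O)C(F)(F)F
Why: Silyl triflate silylation protects all three hindered hydroxyls against the organolithium, amide-base and carbene steps that follow.

Step 9
Reactants: 11 tris(silyl ether) amide; 12 (E)-1-bromoprop-1-ene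
Product: 14 (3E)-1-[(1S,4S,5S,6S)-5,6-bis(tert-butyldimethylsilyloxy)-4-[(tert-butyldimethylsilyloxy)methyl]-1,4-dimethylcyclohept-2-en-1-yl]pent-3-en-2-one, via (E)-prop-1-enyllithium 13 (not isolated)
Conditions: 12, t-BuLi (2 equiv per 12), Et2O, −78 °C; then 11, THF, −78 → 0 °C; cold 1 M HCl work-up
Reagents that add atoms: none
Why: Halogen–lithium exchange with retention of E geometry, then organolithium addition to the tertiary amide, whose stable tetrahedral intermediate collapses to the enone only on hydrolysis.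

Step 10
Reactants: 14 (3E)-1-[(1S,4S,5S,6S)-tris(silyloxy)cycloheptenyl]pent-3-en-2-one
Product: 16 (3E)-1-diazo-1-[(1R,4S,5S,6S)-5,6-bis(tert-butyldimethylsilyloxy)-4-[(tert-butyldimethylsilyloxy)methyl]-1,4-dimethylcyclohept-2-en-1-yl]pent-3-en-2-one, via trifluoroacetyl diketone 15 (not isolated)
Conditions: LiN(SiMe3)2, THF, −78 °C; CF3CO2CH2CF3; dilute HCl; then MsN3, Et3N, H2O, MeCN, 23 °C
Reagents that add atoms: methanesulfonyl azide, CS(=O)(=O)N=[N+]=[N-]
Why: Danheiser detrifluoroacetylative diazo transfer, in which kinetic deprotonation of the enone occurs at its only α′ CH2 (C11), the enolate is trifluoroacetylated, and the sulfonyl azide delivers N2 with loss of the activating group.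

Step 11
Reactants: 16 α-diazo enone
Product: 17 acyl bicyclobutane (E)-1-[4,5-bis(tert-butyldimethylsilyloxy)-6-[(tert-butyldimethylsilyloxy)methyl]-2,6-dimethyltricyclo[5.1.0.0(2,8)]oct-1-yl]but-2-en-1-one
Conditions: Rh2(OAc)4 (1 mol%), CH2Cl2, 23 °C, slow addition of 16
Reagents that add atoms: none
Why: Intramolecular cyclopropanation by an allyl-type carbene generated with Rh2(OAc)4 (the α-allyl diazo carbonyl to bicyclo[1.1.0]butane reaction), in which carbene carbon C11 hangs from quaternary C10 (no β-hydrogen) and can reach the adjacent cis alkene only from its own ring face, so the C11–C4 and C11–C5 bonds and the cyclobutane stereocentres follow from C10.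

Step 12
Reactants: 17 acyl bicyclobutane
Product: 19 7,8,15-tris(tert-butyldimethylsilyloxy)longipinan-1-one, via cyclobutyl iodide 18 (not isolated)
Conditions: LiI, AcOH, MeCN, 23 °C; then Bu3SnH (slow addition), AIBN, PhH, 80 °C
Reagents that add atoms: none
Why: Strain-release conjugate hydroiodination of the acyl bicyclobutane (iodide to C4, proton to C11, the ketone equilibrating through its enol to place the acyl chain anti to the seven-membered bridge) then Bu3SnH-mediated 6-endo-trig Giese cyclisation of the cyclobutyl radical onto the β-carbon of the (E)-enone; the enone can fold over the cyclobutane only on the side of the C5–H bridge, away from the C13 methyl, which puts the C3 methyl on the C5 side as in the target.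

Step 13
Reactants: 19 7,8,15-tris(tert-butyldimethylsilyloxy)longipinan-1-one
Product: 20 7,8,15-trihydroxylongipinan-1-one
Conditions: HF·pyridine, THF/pyridine, 0 → 23 °C
Reagents that add atoms: none
Why: Fluoride-mediated desilylation frees the three hydroxyls without affecting the ketone or any stereocentre.

Step 14
Reactants: 20 7,8,15-trihydroxylongipinan-1-one; 21 angelic acid (3 equiv incorporated)
Product: 23 7,8,15-tris(angeloyloxy)longipinan-1-one (target), via angelic 2,4,6-trichlorobenzoic anhydride 22 (not isolated)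
Conditions: 21 (6 equiv in all), 2,4,6-trichlorobenzoyl chloride (6 equiv), Et3N (12 equiv), PhMe, 23 °C; then 20 (1 equiv), PhMe, 80 °C
Reagents that add atoms: angelic acid (two further molecules of 21), C/C=C(/C)C(=O)O.C/C=C(/C)C(=O)O
Why: Yamaguchi-type mixed-anhydride acylation without a nucleophilic catalyst, in which one molecule of 22 acylates each of the three hydroxyls (so three molecules of 21 are built into 23) while the Z geometry of the angelate is retained.

**Compound list**

1 | 3-methylcyclohex-2-en-1-one | CC1=CC(=O)CCC1 | starting material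
2 | (S)-3-methylcyclohex-2-en-1-ol | CC1=C[C@@H](O)CCC1 | intermediate
3 | N,N-dimethyl-2-[(1S)-1-methylcyclohex-2-en-1-yl]acetamide | CN(C)C(=O)C[C@@]1(C)C=CCCC1 | intermediate
4 | N,N-dimethyl-2-[(1S)-1-methyl-4-oxocyclohex-2-en-1-yl]acetamide | CN(C)C(=O)C[C@@]1(C)C=CC(=O)CC1 | intermediate
5 | L-alanine methyl ester hydrochloride | C[C@H](N)C(=O)OC.Cl | starting material
6 | methyl 2-diazopropanoate | CC(=[N+]=[N-])C(=O)OC | intermediate
7 | methyl (1R,4S)-4-[2-(dimethylamino)-2-oxoethyl]-1,4-dimethyl-7-oxocyclohept-2-ene-1-carboxylate | COC(=O)[C@]1(C)C=C[C@](C)(CC(=O)N(C)C)CCC1=O | intermediate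
8 | methyl (1R,4S,6S)-4-[2-(dimethylamino)-2-oxoethyl]-6-hydroxy-1,4-dimethyl-7-oxocyclohept-2-ene-1-carboxylate (hydroxy keto ester) | COC(=O)[C@]1(C)C=C[C@](C)(CC(=O)N(C)C)C[C@H](O)C1=O | intermediate
9 | 2-[(1R,4S,6S)-1,4-dimethyl-8,9-dioxo-7-oxabicyclo[4.2.1]non-2-en-4-yl]-N,N-dimethylacetamide (bridged keto lactone) | O=C1O[C@H]2C[C@@](C)(CC(=O)N(C)C)C=C[C@]1(C)C2=O | intermediate
10 | 2-[(1S,4S,5S,6S)-5,6-dihydroxy-4-(hydroxymethyl)-1,4-dimethylcyclohept-2-en-1-yl]-N,N-dimethylacetamide | OC[C@]1(C)C=C[C@](C)(CC(=O)N(C)C)C[C@H](O)[C@H]1O | intermediate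
11 | 2-[(1S,4S,5S,6S)-5,6-bis(tert-butyldimethylsilyloxy)-4-[(tert-butyldimethylsilyloxy)methyl]-1,4-dimethylcyclohept-2-en-1-yl]-N,N-dimethylacetamide | CC(C)(C)[Si](C)(C)OC[C@]1(C)C=C[C@](C)(CC(=O)N(C)C)C[C@H](O[Si](C)(C)C(C)(C)C)[C@H]1O[Si](C)(C)C(C)(C)C | intermediate
12 | (E)-1-bromoprop-1-ene | C/C=C/Br | starting material
13 | (E)-prop-1-enyllithium | C/C=C/[Li] | intermediate
14 | (3E)-1-[(1S,4S,5S,6S)-5,6-bis(tert-butyldimethylsilyloxy)-4-[(tert-butyldimethylsilyloxy)methyl]-1,4-dimethylcyclohept-2-en-1-yl]pent-3-en-2-one | CC(C)(C)[Si](C)(C)OC[C@]1(C)C=C[C@](C)(CC(=O)/C=C/C)C[C@H](O[Si](C)(C)C(C)(C)C)[C@H]1O[Si](C)(C)C(C)(C)C | intermediate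
15 | 1-trifluoroacetyl derivative of 14 (trifluoroacetyl diketone, new centre unassigned) | CC(C)(C)[Si](C)(C)OC[C@]1(C)C=C[C@](C)(C(C(=O)C(F)(F)F)C(=O)/C=C/C)C[C@H](O[Si](C)(C)C(C)(C)C)[C@H]1O[Si](C)(C)C(C)(C)C | intermediate
16 | (3E)-1-diazo-1-[(1R,4S,5S,6S)-5,6-bis(tert-butyldimethylsilyloxy)-4-[(tert-butyldimethylsilyloxy)methyl]-1,4-dimethylcyclohept-2-en-1-yl]pent-3-en-2-one | CC(C)(C)[Si](C)(C)OC[C@]1(C)C=C[C@](C)(C(=[N+]=[N-])C(=O)/C=C/C)C[C@H](O[Si](C)(C)C(C)(C)C)[C@H]1O[Si](C)(C)C(C)(C)C | intermediate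
17 | (E)-1-[4,5-bis(tert-butyldimethylsilyloxy)-6-[(tert-butyldimethylsilyloxy)methyl]-2,6-dimethyltricyclo[5.1.0.0(2,8)]oct-1-yl]but-2-en-1-one (acyl bicyclobutane; four-carbon bridge joins the endo positions of the wing carbons; configuration as in SMILES) | CC(C)(C)[Si](C)(C)OC[C@]1(C)[C@H]2[C@@H]3[C@@]2(C(=O)/C=C/C)[C@]3(C)C[C@H](O[Si](C)(C)C(C)(C)C)[C@H]1O[Si](C)(C)C(C)(C)C | intermediate
18 | (E)-1-[3,4-bis(tert-butyldimethylsilyloxy)-5-[(tert-butyldimethylsilyloxy)methyl]-8-iodo-1,5-dimethylbicyclo[4.1.1]octan-7-yl]but-2-en-1-one (cyclobutyl iodide; acyl anti to the four-carbon bridge, epimers at C–I) | CC(C)(C)[Si](C)(C)OC[C@]1(C)[C@H]2C(I)[C@](C)([C@@H]2C(=O)/C=C/C)C[C@H](O[Si](C)(C)C(C)(C)C)[C@H]1O[Si](C)(C)C(C)(C)C | intermediate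
19 | 7,8,15-tris(tert-butyldimethylsilyloxy)longipinan-1-one (configuration as in the target) | CC(C)(C)[Si](C)(C)OC[C@]1(C)[C@H]2[C@@H]3[C@H](C)CC(=O)[C@H]2[C@]3(C)C[C@H](O[Si](C)(C)C(C)(C)C)[C@H]1O[Si](C)(C)C(C)(C)C | intermediate
20 | 7,8,15-trihydroxylongipinan-1-one = 4,5-dihydroxy-3-(hydroxymethyl)-3,7,11-trimethyltricyclo[5.4.0.0(2,8)]undecan-9-one (configuration as in the target) | OC[C@]1(C)[C@H]2[C@@H]3[C@H](C)CC(=O)[C@H]2[C@]3(C)C[C@H](O)[C@H]1O | intermediate
21 | angelic acid, (Z)-2-methylbut-2-enoic acid | C/C=C(/C)C(=O)O | starting material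
22 | angelic 2,4,6-trichlorobenzoic anhydride | C/C=C(/C)C(=O)OC(=O)c1c(Cl)cc(Cl)cc1Cl | intermediate
23 | 7,8,15-tris(angeloyloxy)longipinan-1-one, CNP0214984.1 | C/C=C(/C)C(=O)OC[C@]1(C)[C@H]2[C@@H]3[C@H](C)CC(=O)[C@H]2[C@]3(C)C[C@H](OC(=O)/C(C)=C\C)[C@H]1OC(=O)/C(C)=C\C | target

**Step count**
Total steps: 14. Longest linear sequence: 13 (steps 1–3 and 5–14; step 4 is a one-step branch).

**Three steps most likely to fail, with fallbacks**

Step 5 (proposed new ring expansion; risks are alkyl instead of vinyl migration, pyrazoline formation, and poor control at C6). The fallback uses known chemistry, sets out from 4 and returns at 7. CH2=C(CH3)MgBr with CeCl3 adds 1,2 to 4 to give the tertiary dienol F1 (both carbinol epimers; this centre is destroyed later). Hydroxyl-directed epoxidation with VO(acac)2 and t-BuOOH gives the epoxy alcohol F2, and the diastereomer with the epoxide configuration shown is separated. BF3·OEt2 at −78 °C then triggers the semipinacol ring expansion of the 2,3-epoxy alcohol (vinyl shift anti to the breaking C–O bond) to give the hydroxymethyl ketone F3. Dess–Martin oxidation gives the keto aldehyde F4, and Pinnick oxidation (NaClO2, NaH2PO4, 2-methylbut-2-ene) gives the keto acid F5, which is esterified at once with Me3SiCHN2 in MeOH to give 7.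

Step 11 (strained bridged bicyclobutane by carbene addition; risks are C–H insertion, 1,2-alkyl shift or ylide formation). The fallback sets out from 14 and returns at 17 by two successive 3-exo-tet alkylations instead of a carbene. mCPBA with NaHCO3 epoxidises the ring alkene on the face of the two methyl groups, anti to the side chain, to give the epoxy enone F6. LiN(SiMe3)2 forms the α′-enolate, which opens the epoxide at C4 to give the cyclopropyl carbinol F7. MsCl and Et3N give the mesylate F8, and KOtBu in THF effects 1,3-elimination (C11 carbanion displaces the C5 mesylate) to give 17.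

Step 12 (risks are the wrong C11 epimer of iodide 18, which cannot cyclise, and simple reduction of the radical). The fallback sets out from 17 and returns at 19, forming the same C3–C4 bond from the other partner with the acyl group still locked on the bicyclobutane. LiN(iPr)2 with HMPA at −78 °C followed by AcOH (kinetic α-protonation of the dienolate) deconjugates the enone to the but-3-enoyl bicyclobutane F9. Fe(acac)3 (cat.) and PhSiH3 in EtOH then transfer a hydrogen atom to the terminal alkene; the secondary C3 radical, held by the tether over the open convex face of the bicyclobutane, adds to C4 with strain release, and the resulting C11 radical α to the ketone is reduced to give 19.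

**Further compounds**

F1 | step 5 | N,N-dimethyl-2-[(1S)-4-hydroxy-1-methyl-4-(prop-1-en-2-yl)cyclohex-2-en-1-yl]acetamide (both carbinol epimers) | CC(=C)C1(O)C=C[C@](C)(CC(=O)N(C)C)CC1
F2 | step 5 | N,N-dimethyl-2-[(1S)-4-hydroxy-1-methyl-4-(2-methyloxiran-2-yl)cyclohex-2-en-1-yl]acetamide (epoxide configuration as shown) | C[C@@]1(CO1)C2(O)C=C[C@](C)(CC(=O)N(C)C)CC2
F3 | step 5 | 2-[(1S,4S)-4-(hydroxymethyl)-1,4-dimethyl-5-oxocyclohept-2-en-1-yl]-N,N-dimethylacetamide | OC[C@]1(C)C=C[C@](C)(CC(=O)N(C)C)CCC1=O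
F4 | step 5 | 2-[4-formyl-1,4-dimethyl-5-oxocyclohept-2-en-1-yl]-N,N-dimethylacetamide (configuration as in 7) | O=C[C@]1(C)C=C[C@](C)(CC(=O)N(C)C)CCC1=O
F5 | step 5 | 4-[2-(dimethylamino)-2-oxoethyl]-1,4-dimethyl-7-oxocyclohept-2-ene-1-carboxylic acid (configuration as in 7) | OC(=O)[C@]1(C)C=C[C@](C)(CC(=O)N(C)C)CCC1=O
F6 | step 11 | 2,3-epoxide of 14 (oxirane on the face of the two ring methyl groups) | CC(C)(C)[Si](C)(C)OC[C@]1(C)[C@H]2O[C@H]2[C@](C)(CC(=O)/C=C/C)C[C@H](O[Si](C)(C)C(C)(C)C)[C@H]1O[Si](C)(C)C(C)(C)C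
F7 | step 11 | bicyclo[5.1.0]octan-2-ol with 8-[(E)-but-2-enoyl] group (cyclopropyl carbinol from epoxide opening) | CC(C)(C)[Si](C)(C)OC[C@]1(C)[C@@H](O)[C@@H]2[C@@H](C(=O)/C=C/C)[C@]2(C)C[C@H](O[Si](C)(C)C(C)(C)C)[C@H]1O[Si](C)(C)C(C)(C)C
F8 | step 11 | methanesulfonate of F7 | CC(C)(C)[Si](C)(C)OC[C@]1(C)[C@@H](OS(C)(=O)=O)[C@@H]2[C@@H](C(=O)/C=C/C)[C@]2(C)C[C@H](O[Si](C)(C)C(C)(C)C)[C@H]1O[Si](C)(C)C(C)(C)C
F9 | step 12 | but-3-enoyl analogue of 17 (deconjugated acyl bicyclobutane) | CC(C)(C)[Si](C)(C)OC[C@]1(C)[C@H]2[C@@H]3[C@@]2(C(=O)CC=C)[C@]3(C)C[C@H](O[Si](C)(C)C(C)(C)C)[C@H]1O[Si](C)(C)C(C)(C)C
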